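A charge of 0.78 mM of initiator cannot consume 0.0705 M of starting material one for one, yet the theta run does so by 25.0 min, so each start must be passed along a chain. I therefore suspect that a small carrier concentration sets the order of the rate, and I read it through the runs.

| setting | beta | theta | zeta | flask |
|---|---|---|---|---|
| starting material | 0.078 M | 0.078 M | 0.078 M | 0.078 M |
| partner | 0.078 M | 0.31 M | 0.156 M | 0.156 M |
| initiator | 0.78 mM | 0.78 mM | 1.6 mM | 0.78 mM |
| remark | run made earlier | run made earlier | run made earlier |  |
| time |  |  |  | 25 min |

| run | time / min | target / % | starting material / % |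
|---|---|---|---|
| beta | 2.00 | 4.1 | 96.2 |
| beta | 3.00 | 4.7 | 93.7 |
| beta | 6.00 | 9.3 | 89.9 |
| beta | 10.0 | 13.8 | 83.7 |
| beta | 15.0 | 17.4 | 76.1 |
| beta | 25.0 | 25.8 | 63.6 |
| theta | 1.50 | 8.5 | 91.9 |
| theta | 5.00 | 25.4 | 72.1 |
| theta | 8.00 | 37.2 | 57.1 |
| theta | 15.0 | 59.4 | 31.9 |
| theta | 20.0 | 70.0 | 18.1 |
| theta | 25.0 | 78.0 | 9.6 |
| zeta | 2.00 | 7.7 | 90.2 |
| zeta | 6.00 | 22.8 | 73.9 |
| zeta | 12.0 | 40.4 | 53.5 |
| zeta | 20.0 | 58.4 | 33.0 |
| zeta | 25.0 | 66.6 | 22.6 |

(standard deviation of a reading: 0.5 percentage points)

* how much target the flask holds at 25 min, in percent of the starting material charged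
* how much starting material the flask holds at 25 min, in percent of the starting material charged

My gauge is κ = ln(charged/left)/t, a pseudo-first-order constant read at 25 min:

κ(beta) = 0.0181 /min, κ(theta) = 0.0937 /min, κ(zeta) = 0.0595 /min

But the decay is not truly first order: theta reads 0.0654 /min at 5.00 min, less than at the end. So κ is a clock reading, and I compare runs at one time.

Order in partner, beta to theta: 1.19

That order is not a clean number, but the flask's c(partner) lies above beta's and below theta's, so I interpolate. This gives the flask's clock constant, 0.0414 /min.

Two runs are thin support, so I test it on zeta: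

Order in initiator: ln(κ(zeta)/κ(flask))/ln(c(initiator) ratio) = 0.506

That is close to 0.5, as expected for carriers born in proportion to c(initiator) and ended in pairs. Then:

Starting material left: 35.6 %

For target, the flask shares its initiator with beta, where target is 70.9 % of what was consumed, and its partner with zeta, at 86.0 %. I take the mean, which is crude:

Target: 50.6 %

The forecast, “The flask should therefore follow zeta on a stretched clock”, gives 45 % starting material, more than mine, and 47.5 % target.

The flask gives 37.0 % starting material and 51.8 % target.

    initiator → 2 initiating radical (k = 4.80 × 10⁻⁵ /s)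
    starting material + initiating radical → capped initiator + first chain carrier (k = 2.10 × 10⁵ /M/s)
    partner + first chain carrier ⇌ target + second chain carrier (K = 0.200, k = 3300 /M/s)
    starting material + second chain carrier → released group + first chain carrier (k = 17000 /M/s)
    2 first chain carrier → ended chains A (k = 4.70 × 10⁶ /M/s)
    2 second chain carrier → ended chains B (k = 1.60 × 10⁶ /M/s)
    partner + target → over-reaction product (k = 7.90 × 10⁻⁴ /M/s)
    starting material + target → side product (k = 0.00470 /M/s)
    crystals ⇌ target, rate k9*(cs9 - [target]) while solid is left; crystals form when [target] > cs9 (solubility = 8.80 mM, k = 0.00890 /s)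

Its κ is thus 0.0397 /min, against my 0.0414 /min. At 25.0 min the forward partner step uses first chain carrier 470 times as fast as the pairing into ended chains A. Now take a neighbour, the same flask but with 0.27 M of partner, and scale the κ the flask really showed:

κ(neighbour) = κ(flask) × (partner ratio)^order = 0.0764 /min, so left = 14.8 %

The neighbour flask holds 13.8 % starting material.

The numbers in the tables are simulated from invented constants.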